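The 1,2-dioxane (ring A: C3–C4–C5–C6–O–O) is cut into a C6–O–O unit and a C5–C4–C3 unit. A peroxyketal of the side-chain methyl ketone ionises to a peroxycarbenium ion at C6; the terminal CH2 (C5) of an allylsilane that already carries the C1–C3 acrylate adds to it, and the freed hydroperoxide closes ring A by conjugate addition to C3. One flask thus forges C5–C6 and O–C3 and exploits the β-peroxy ester array C6(OO)–C5–C4–C3–C2–C1(=O). The exocyclic C4 methylene left by the allylsilane is then protonated and captured by the ester, which gives the cis-fused lactone (ring B) and the C4 methyl.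

Key step: step 8

Remark: atom labels C1–C16 are those of the target chain (C1 lactone carbonyl, O–O on C3 and C6, methyls on C4, C6 and C8, phenyl on C16); the antipodes named for the ferrocenyl diphosphine (step 4) and the imidodiphosphorimidate (step 8) are assumed to give 8R and 6R, and the mirror-image ligand or catalyst is used if the first run shows the opposite sense.

Step 1
Reactants: 1 cyclopropyl(phenyl)methanol
Product: 2 [(1E)-4-bromobut-1-en-1-yl]benzene
Conditions: HBr (48% aq), 0 → 23 °C
Reagents that add atoms: hydrogen bromide (Br)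
Why: Julia cyclopropylcarbinyl-to-homoallyl rearrangement, in which ionisation of the benzylic carbinol and opening of the ring by bromide should give the conjugated styrene with the favoured E geometry.

Step 2
Reactants: 2 [(1E)-4-bromobut-1-en-1-yl]benzene; 3 cyclopropanecarbaldehyde
Product: 5 (4E)-1-cyclopropyl-5-phenylpent-4-en-1-ol (racemic), via homocinnamyl Grignard reagent 4 (not isolated)
Conditions: Mg, THF, 23 → 40 °C; then 3, −20 → 0 °C; aq NH4Cl
Reagents that add atoms: none
Why: Grignard addition to an aldehyde, whose racemic carbinol centre is destroyed in step 3.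

Step 3
Reactants: 5 (4E)-1-cyclopropyl-5-phenylpent-4-en-1-ol
Product: 7 [(1E,5E)-8-bromoocta-1,5-dien-1-yl]benzene, via cyclopropylcarbinyl bromide 6 (not isolated)
Conditions: PBr3, LiBr, 2,4,6-collidine, Et2O, −30 → 0 °C; then ZnBr2, Et2O, 0 → 23 °C
Reagents that add atoms: phosphorus tribromide (BrP(Br)Br)
Why: Julia–Johnson rearrangement, in which ZnBr2 equilibrates the cyclopropylcarbinyl bromide through its cation and the ring should open with the chain anti to the breaking bond, so that the new C11=C12 bond is E.

Step 4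
Reactants: 7 [(1E,5E)-8-bromoocta-1,5-dien-1-yl]benzene; 8 (3E)-pent-3-en-2-one
Product: 10 (4R,7E,11E)-4-methyl-12-phenyldodeca-7,11-dien-2-one, via dienyl Grignard reagent 9 (not isolated)
Conditions: Mg, Et2O, 23 °C; then 8, CuBr·SMe2 (5 mol %), (S)-1-[(Rp)-2-(diphenylphosphino)ferrocenyl]ethyldicyclohexylphosphine (6 mol %), t-BuOMe, −75 °C; aq NH4Cl
Reagents that add atoms: none
Why: Copper-catalysed enantioselective conjugate addition of a Grignard reagent to an acyclic enone, in which the chiral diphosphine–copper complex selects the enone face and should set C8 (R) while low temperature in t-BuOMe suppresses 1,2-addition.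

Step 5
Reactants: 10 (4R,7E,11E)-4-methyl-12-phenyldodeca-7,11-dien-2-one
Product: 11 (2RS,4R,7E,11E)-2-hydroperoxy-2-methoxy-4-methyl-12-phenyldodeca-7,11-diene (both C2 epimers)
Conditions: urea·H2O2, Sc(OTf)3 (10 mol %), MeOH, 23 °C
Reagents that add atoms: methanol (CO); urea–hydrogen peroxide (NC(N)=O.OO)
Why: Lewis-acid-catalysed perketalisation, in which the oxocarbenium ion formed in methanol is trapped by H2O2; the ketal centre forms as both epimers, which does not matter because it becomes planar in step 8, and the alkenes should be inert to H2O2 without an epoxidation catalyst.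

Step 6
Reactants: 11 (2RS,4R,7E,11E)-2-hydroperoxy-2-methoxy-4-methyl-12-phenyldodeca-7,11-diene
Product: 12 tert-butyl{[(2RS,4R,7E,11E)-2-methoxy-4-methyl-12-phenyldodeca-7,11-dien-2-yl]peroxy}dimethylsilane
Conditions: t-BuMe2SiCl, imidazole, DMF, 0 → 23 °C
Reagents that add atoms: tert-butylchlorodimethylsilane (CC(C)(C)[Si](C)(C)Cl)
Why: O-silylation of the hydroperoxide masks the acidic O–H for the Lewis-acid step, and the bulky silyl group makes the peroxide oxygen a poor internal nucleophile.

Step 7
Reactants: 13 (2-bromoprop-2-en-1-yl)trimethylsilane; 14 tert-butyl prop-2-enoate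
Product: 15 tert-butyl (2E)-4-[(trimethylsilyl)methyl]penta-2,4-dienoate
Conditions: Pd(OAc)2 (5 mol %), P(o-tol)3 (10 mol %), Et3N, MeCN, 80 °C
Reagents that add atoms: none
Why: Heck reaction (oxidative addition of the vinyl bromide to zerovalent palladium, syn insertion of the acrylate, syn β-hydride elimination), which should give the E-dienoate and leave the allylsilane untouched under amine-base conditions.

Step 8
Reactants: 12 tert-butyl{[(2RS,4R,7E,11E)-2-methoxy-4-methyl-12-phenyldodeca-7,11-dien-2-yl]peroxy}dimethylsilane; 15 tert-butyl (2E)-4-[(trimethylsilyl)methyl]penta-2,4-dienoate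
Product: 18 tert-butyl (3S,6R,8R,11E,15E)-3,6-epidioxy-6,8-dimethyl-4-methylidene-16-phenylhexadeca-11,15-dienoate, via allylated silyl peroxide 16 (not isolated), via hydroperoxide 17 (not isolated)
Conditions: (S,S)-imidodiphosphorimidate Brønsted acid (BINOL-derived, N-triflyl, 3,3′-aryl walls; 5 mol %), 15 (2 equiv), toluene, −78 → −40 °C; then Et3N·3HF, THF, −40 → 0 °C; then Et2NH, CF3CH2OH, 0 → 23 °C; chromatographic separation of the C3 epimers
Reagents that add atoms: none
Why: Proposed new method: the catalyst, silylated in the flask by 15, abstracts methoxide from either ketal epimer of 12 to give one planar silylperoxycarbenium ion paired with the confined chiral anion, the terminal CH2 of 15 (future C5) adds to C6, the β-silyl cation returns Me3Si+ to the anion to give 16, fluoride frees hydroperoxide 17, and its terminal oxygen adds to C3 of the enoate under amine catalysis. The closest known reaction types are the Hosomi–Sakurai allylation of peroxyketals through peroxycarbenium ions, counteranion-directed silylium catalysis of additions to ketone- and acetal-derived oxocarbenium ions, and the amine-mediated peroxy-Michael cyclisation of hydroperoxy enoates to 1,2-dioxanes; new is the transfer of chiral-anion control to a peroxycarbenium ion. Ring A closes in a 6-exo-trig conjugate addition. C6 (R) is set by the catalyst, which has to expose the Si face of the C=O+ plane (O > CH2 > CH3) and so tell methyl from the branched CH2 arm, while the remote C8 methyl should neither help nor hinder. C3 is set in the ring closure, where a chair-like transition state offers little bias (the axial site at C6 faces only the sp2 C4 and a ring oxygen), so both C3 epimers are expected, 18 (3S) is separated and its 3R epimer is returned to the mixture by base-induced retro-Michael/re-addition. The step needs ionisation of the methoxy and not the silylperoxy group (the more basic oxygen leaves), loss of Me3Si+ from the β-silyl cation before the peroxide oxygen can close a dioxolane (small silyl on carbon, bulky silyl on oxygen), capture by 15 before the C11=C12 alkene attacks the cation (excess 15, low temperature), and 1,4- rather than 1,6-addition (6-exo at the ester-activated C3 against 6-endo at the terminal CH2).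

Step 9
Reactants: 18 tert-butyl (3S,6R,8R,11E,15E)-3,6-epidioxy-6,8-dimethyl-4-methylidene-16-phenylhexadeca-11,15-dienoate
Product: 19 (3S,4S,6R,8R,11E,15E)-3,6-epidioxy-4,6,8-trimethyl-16-phenylhexadeca-11,15-dien-4-olide (target; cis-fused 1,2-dioxane/γ-lactone)
Conditions: TfOH (10 mol %), CH2Cl2, −40 → 0 °C
Reagents that add atoms: none
Why: Brønsted-acid-catalysed Markovnikov hydro-acyloxylation, in which protonation of the 1,1-disubstituted alkene gives the tertiary C4 cation (and the C4 methyl) and the ester carbonyl held on C3 captures it 5-exo with loss of 2-methylpropene, so the lactone can only be cis-fused and C4 (S) follows from C3 (S), while catalytic acid at low temperature should spare the styrene and the peroxide.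

Compound list
1 | cyclopropyl(phenyl)methanol (racemic) | OC(c1ccccc1)C1CC1 | starting material
2 | [(1E)-4-bromobut-1-en-1-yl]benzene | BrCC/C=C/c1ccccc1 | intermediate
3 | cyclopropanecarbaldehyde | O=CC1CC1 | starting material
4 | bromido[(3E)-4-phenylbut-3-en-1-yl]magnesium | Br[Mg]CC/C=C/c1ccccc1 | intermediate
5 | (4E)-1-cyclopropyl-5-phenylpent-4-en-1-ol (racemic) | OC(CC/C=C/c1ccccc1)C1CC1 | intermediate
6 | [(1E)-5-bromo-5-cyclopropylpent-1-en-1-yl]benzene (racemic) | BrC(CC/C=C/c1ccccc1)C1CC1 | intermediate
7 | [(1E,5E)-8-bromoocta-1,5-dien-1-yl]benzene | BrCC/C=C/CC/C=C/c1ccccc1 | intermediate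
8 | (3E)-pent-3-en-2-one | C/C=C/C(C)=O | starting material
9 | bromido[(3E,7E)-8-phenylocta-3,7-dien-1-yl]magnesium | Br[Mg]CC/C=C/CC/C=C/c1ccccc1 | intermediate
10 | (4R,7E,11E)-4-methyl-12-phenyldodeca-7,11-dien-2-one | C[C@H](CC/C=C/CC/C=C/c1ccccc1)CC(C)=O | intermediate
11 | (2RS,4R,7E,11E)-2-hydroperoxy-2-methoxy-4-methyl-12-phenyldodeca-7,11-diene (both C2 epimers) | C[C@H](CC/C=C/CC/C=C/c1ccccc1)CC(C)(OC)OO | intermediate
12 | tert-butyl{[(2RS,4R,7E,11E)-2-methoxy-4-methyl-12-phenyldodeca-7,11-dien-2-yl]peroxy}dimethylsilane (both C2 epimers) | C[C@H](CC/C=C/CC/C=C/c1ccccc1)CC(C)(OC)OO[Si](C)(C)C(C)(C)C | intermediate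
13 | (2-bromoprop-2-en-1-yl)trimethylsilane | C=C(Br)C[Si](C)(C)C | starting material
14 | tert-butyl prop-2-enoate | C=CC(=O)OC(C)(C)C | starting material
15 | tert-butyl (2E)-4-[(trimethylsilyl)methyl]penta-2,4-dienoate | C=C(C[Si](C)(C)C)/C=C/C(=O)OC(C)(C)C | intermediate
16 | tert-butyl (2E,6R,8R,11E,15E)-6-{[tert-butyl(dimethyl)silyl]peroxy}-6,8-dimethyl-4-methylidene-16-phenylhexadeca-2,11,15-trienoate | C[C@H](CC/C=C/CC/C=C/c1ccccc1)C[C@](C)(CC(=C)/C=C/C(=O)OC(C)(C)C)OO[Si](C)(C)C(C)(C)C | intermediate
17 | tert-butyl (2E,6R,8R,11E,15E)-6-hydroperoxy-6,8-dimethyl-4-methylidene-16-phenylhexadeca-2,11,15-trienoate | C[C@H](CC/C=C/CC/C=C/c1ccccc1)C[C@](C)(CC(=C)/C=C/C(=O)OC(C)(C)C)OO | intermediate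
18 | tert-butyl (3S,6R,8R,11E,15E)-3,6-epidioxy-6,8-dimethyl-4-methylidene-16-phenylhexadeca-11,15-dienoate, i.e. tert-butyl 2-{(3S,6R)-6-methyl-4-methylidene-6-[(2R,5E,9E)-2-methyl-10-phenyldeca-5,9-dien-1-yl]-1,2-dioxan-3-yl}acetate | C[C@H](CC/C=C/CC/C=C/c1ccccc1)C[C@]1(C)CC(=C)[C@H](CC(=O)OC(C)(C)C)OO1 | intermediate
19 | (3S,4S,6R,8R,11E,15E)-3,6-epidioxy-4,6,8-trimethyl-16-phenylhexadeca-11,15-dien-4-olide | C[C@H](CC/C=C/CC/C=C/c1ccccc1)C[C@]1(C)C[C@]2(C)OC(=O)C[C@@H]2OO1 | target

Total step count: 9. Longest linear sequence: 8 steps (steps 1–6, 8 and 9); step 7 is a one-step branch.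

Steps most likely to fail

Step 8. What may go wrong: the ion pair may not distinguish methyl from the CH2 arm, so that C6 forms without facial selectivity. Turnover with the electron-poor allylsilane may be slow, so that the cation is captured by the C11=C12 alkene or fragments. The β-silyl cation may be closed by the peroxide oxygen to a 1,2-dioxolane, or the ring closure may go 1,6. The fallback makes the two bonds one after the other with established achiral reagents and replaces catalyst control by separation; it sets out from 12 and 15 and comes back at 18. TMSOTf (or TiCl4) in CH2Cl2 at −78 °C should give tert-butyl (2E,6RS,8R,11E,15E)-6-{[tert-butyl(dimethyl)silyl]peroxy}-6,8-dimethyl-4-methylidene-16-phenylhexadeca-2,11,15-trienoate F1 as both C6 epimers. Et3N·3HF then gives the hydroperoxides tert-butyl (2E,6RS,8R,11E,15E)-6-hydroperoxy-6,8-dimethyl-4-methylidene-16-phenylhexadeca-2,11,15-trienoate F2. Et2NH in CF3CH2OH closes them to the stereoisomer mixture tert-butyl (3RS,6RS,8R,11E,15E)-3,6-epidioxy-6,8-dimethyl-4-methylidene-16-phenylhexadeca-11,15-dienoate F3, from which 18 is isolated by preparative HPLC.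

Step 9. What may go wrong: hydride shift or O–O heterolysis at the cation next to the peroxide-bearing C3, migration of the alkene into the ring, or protonation of the styrene. The fallback avoids a free cation by going through an iodonium ion; it sets out from 18 and comes back at 19. TMSOTf and 2,6-lutidine in CH2Cl2, followed by aqueous work-up, cleave the tert-butyl ester to 2-{(3S,6R)-6-methyl-4-methylidene-6-[(2R,5E,9E)-2-methyl-10-phenyldeca-5,9-dien-1-yl]-1,2-dioxan-3-yl}acetic acid F4. Iodolactonisation (I2, NaHCO3, MeCN, 0 °C) should give the cis-fused (3S,4S,6R,8R,11E,15E)-3,6-epidioxy-4-(iodomethyl)-6,8-dimethyl-16-phenylhexadeca-11,15-dien-4-olide F5. Radical deiodination with (Me3Si)3SiH and Et3B/air in toluene at 0 °C then gives 19.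

Step 4. What may go wrong: poor facial selectivity on the small β-methyl enone and competing 1,2-addition of the long-chain Grignard reagent. The fallback makes the other bond at C8 (C8–CH3 instead of C8–C9), which is the direction with the broadest precedent; it sets out from 7 and comes back at 10. Grignard reagent 9 is formylated with DMF to (4E,8E)-9-phenylnona-4,8-dienal F6. Wittig reaction with 1-(triphenylphosphoranylidene)propan-2-one gives (3E,7E,11E)-12-phenyldodeca-3,7,11-trien-2-one F7. MeMgBr is then added under CuBr·SMe2/(R,Sp)-ferrocenyl diphosphine catalysis to give 10.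

Further compounds
F1 | step 8 | tert-butyl (2E,6RS,8R,11E,15E)-6-{[tert-butyl(dimethyl)silyl]peroxy}-6,8-dimethyl-4-methylidene-16-phenylhexadeca-2,11,15-trienoate | C[C@H](CC/C=C/CC/C=C/c1ccccc1)CC(C)(CC(=C)/C=C/C(=O)OC(C)(C)C)OO[Si](C)(C)C(C)(C)C
F2 | step 8 | tert-butyl (2E,6RS,8R,11E,15E)-6-hydroperoxy-6,8-dimethyl-4-methylidene-16-phenylhexadeca-2,11,15-trienoate | C[C@H](CC/C=C/CC/C=C/c1ccccc1)CC(C)(CC(=C)/C=C/C(=O)OC(C)(C)C)OO
F3 | step 8 | tert-butyl (3RS,6RS,8R,11E,15E)-3,6-epidioxy-6,8-dimethyl-4-methylidene-16-phenylhexadeca-11,15-dienoate | C[C@H](CC/C=C/CC/C=C/c1ccccc1)CC1(C)CC(=C)C(CC(=O)OC(C)(C)C)OO1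
F4 | step 9 | 2-{(3S,6R)-6-methyl-4-methylidene-6-[(2R,5E,9E)-2-methyl-10-phenyldeca-5,9-dien-1-yl]-1,2-dioxan-3-yl}acetic acid | C[C@H](CC/C=C/CC/C=C/c1ccccc1)C[C@]1(C)CC(=C)[C@H](CC(=O)O)OO1
F5 | step 9 | (3S,4S,6R,8R,11E,15E)-3,6-epidioxy-4-(iodomethyl)-6,8-dimethyl-16-phenylhexadeca-11,15-dien-4-olide | C[C@H](CC/C=C/CC/C=C/c1ccccc1)C[C@]1(C)C[C@]2(CI)OC(=O)C[C@@H]2OO1
F6 | step 4 | (4E,8E)-9-phenylnona-4,8-dienal | O=CCC/C=C/CC/C=C/c1ccccc1
F7 | step 4 | (3E,7E,11E)-12-phenyldodeca-3,7,11-trien-2-one | CC(=O)/C=C/CC/C=C/CC/C=C/c1ccccc1
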